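The earlier runs and the new flask were computed with made-up constants; noise was put on by code.

The constants we can carry to this flask come from the earlier runs, and there are two: a full rate and a lost time.

| setting | Sunday's | Thursday's | flask |
|---|---|---|---|
| Z | 0.088 M | 0.088 M | 0.088 M |
| X | 0.044 M | 0.18 M | 0.0880 M |
| G | 8.8 mM | 8.8 mM | 8.80 mM |
| J | 20 mM (held) | 20 mM (held) | 20 mM (held) |
| remark | run made earlier | run made earlier |  |
| time |  |  | 3.0 h |

| run | time / h | Z / % | Wa / % |
|---|---|---|---|
| Sunday's | 0.417 | 98.9 | 1.3 |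
| Sunday's | 0.833 | 94.8 | 3.8 |
| Sunday's | 1.33 | 92.0 | 8.1 |
| Sunday's | 1.50 | 89.7 | 10.5 |
| Sunday's | 2.00 | 85.4 | 12.9 |
| Sunday's | 2.50 | 80.9 | 17.0 |
| Sunday's | 3.00 | 77.3 | 19.7 |
| Thursday's | 0.250 | 99.6 | 0 |
| Thursday's | 0.333 | 99.1 | 1.4 |
| Thursday's | 0.500 | 97.6 | 2.0 |
| Thursday's | 0.833 | 95.6 | 4.4 |
| Thursday's | 1.33 | 91.9 | 8.0 |
| Thursday's | 2.00 | 84.6 | 13.4 |
| Thursday's | 3.00 | 76.4 | 20.7 |

(scatter of a reading: 0.5 percentage points)

1. part of the Z that has reacted at 3.0 h
2. pH of the solution at 3.0 h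

From 1.33 h to 3.00 h, Sunday's run lost Z at 7.75 mM h⁻¹ and Thursday's at 8.17 mM h⁻¹, though X went from 0.044 M to 0.18 M. So we leave X out and keep their mean, 7.96 mM h⁻¹, as the full rate: the amount of Z used per hour once a run is going. None of J is in solution at the start. Both runs charged the same 0.088 M of Z, and we assume, without a test from them, that the rate does not follow [Z], so we count it as an amount, not as a share of Z.

The start is slower: Sunday's first reading gives 2.32 mM h⁻¹, a factor 0.291 of the full rate. Added up, this hold-up is a lost time: running the full rate back from the mean of the last readings gives 0.440 h. So in 3.0 h our flask works at full rate for 2.56 h, a factor 0.853 of its time, and we reckon 23.1% of Z reacted. The runs show no pH, so we reckon none.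

The forecast says 23% (21.5% to 24.5%) and pH 7.5 (5.5 to 9.5), the pH being “a guess, because the buffer pKa is not given”.

The flask gives 22.6% reacted and pH 9.48.

    J ⇌ D, rate k1*(csat - [D]) (kL = 0.00970 min⁻¹)
    G ⇌ X + E, settled at all times (K = 7.90 × 10⁻¹⁰ M)
    Zu ⇌ D + E, settled at all times (K = 5.00 × 10⁻⁸ M)
    D + Wa → DWa (k = 0.240 M⁻¹ min⁻¹)
    Z + D → E + Wa + Q (k = 0.320 M⁻¹ min⁻¹)

The neighbour charged with 0.22 M of Z, time and all else held, tests the rate counted as an amount. Our full rate and working time give it 20.4 mM of Z used, which is 9.26% of its charge. It gives 12.3%, which is 27.1 mM of Z against 19.9 mM in our flask. So with 2.50 times the Z, the neighbour used 1.36 times the amount.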